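In percentage points the isomer readings are thin: each carries a scatter of 1 percentage point, and at 40.0 h the birch run shows 1.6 % of isomer of the product and the larch run 0.8 %. Yet they must settle my next run: if purity of the target counts, do I charge more precatalyst and stop early, as in beta, or charge less and wait, as in zeta?

the same everywhere: starting material 20 mM

|  | coupling partner | protic impurity | precatalyst | remark | time |
|---|---|---|---|---|---|
| birch | 60 mM | 20 mM | 30 µM | run made earlier |  |
| larch | 60 mM | 20 mM | 50 µM | run made earlier |  |
| beta | 60.0 mM | 20.0 mM | 60 µM |  | 12 h |
| zeta | 60.0 mM | 20.0 mM | 40 µM |  | 50 h |

- birch (time / h: target / %, isomer of the product / %): 3.00: 0, 0; 4.00: 0, 0.3; 6.00: 2.1, 0; 10.0: 2.0, 0; 15.0: 3.7, 0; 25.0: 7.3, 0; 40.0: 15.5, 1.6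
- larch (time / h: target / %, isomer of the product / %): 2.00: 0, 0; 5.00: 0.7, 0; 10.0: 3.0, 0.8; 15.0: 4.9, 0.1; 20.0: 9.1, 0.9; 30.0: 16.5, 0; 40.0: 21.9, 0.8

(each reading ± 1 percentage point)

* which of the two ends with the higher share of target in all that became target or isomer of the product ("neither" if they lie within 2 percentage points) (beta / zeta / neither)
* share of target in all that became target or isomer of the product, beta
* share of target in all that became target or isomer of the product, zeta

I assume that the isomer of the product is made from target by the same catalyst that makes target. The isomer's rate then goes as catalyst times target and the target's rate as catalyst, so the catalyst cancels. Thus c(isomer of the product) is g times c(target) squared, each taken as a fraction of the starting material charged. The share of target, the selectivity, is then one over one plus g times c(target). Weighting the three latest readings with target above 16.5 % or near it, I read 0.212 for g, the isomer coefficient, a rough reading given that scatter.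

Scaling the larch readings around 12 h by precatalyst, I expect 4.74 % target in beta. Extending the mean of both runs along the late birch slope, I expect 24.2 % in zeta. So with the target I expect in beta at its own 12 h, g gives 99.0 % for beta. With the target I expect in zeta at its own 50 h, g gives 95.1 % for zeta. My share for beta stands above my share for zeta by more than the margin of 2 points, so I choose beta.

The forecast differs from my reckoning: it gives 97 % for beta and 95.5 % for zeta, and answers neither, on these grounds: “Beta may be slightly higher, but the gap probably lies within 2 points”.

The flask gives 98.9 % for beta and 94.1 % for zeta, so beta ends higher, by 4.8 points against the forecast's 1.5 points.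

    starting material + catalyst intermediate A → catalyst intermediate B (k = 2700 L mol⁻¹ h⁻¹)
    catalyst intermediate B → released group + catalyst intermediate C (k = 500 h⁻¹)
    coupling partner + precatalyst → free catalyst + spent reagent (k = 0.400 L mol⁻¹ h⁻¹)
    catalyst intermediate C → free catalyst + target (k = 18.0 h⁻¹)
    coupling partner + free catalyst → catalyst intermediate A (k = 1000 L mol⁻¹ h⁻¹)
    starting material + protic impurity → quenched substrate (k = 3.20 L mol⁻¹ h⁻¹)
    target + free catalyst ⇌ isomer of the product + free catalyst, rate k7*[free catalyst]*[target] forward; the back reaction follows from the equilibrium constant (K = 17.0, k = 1400 L mol⁻¹ h⁻¹)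

In zeta, starting material meeting protic impurity has half its turnover done by 8.25 h, while coupling partner meeting free catalyst reaches that mark at 27.7 h. At 50.0 h zeta holds 23.3 % target beside 68.8 % quenched substrate. With the simulated targets, g gives 99.1 % for beta and 95.3 % for zeta.

In the neighbour of zeta charged with 50 mM of protic impurity, target stands at 6.64 % at 50.0 h, so g gives a share of 98.6 %. The computed share there is 98.4 %.

The numbers in the tables come from a simulation for an exercise; the scatter is artificial.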